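## Remarks on the chemistry (assumptions, one line each)

- Atom numbers C1–C11 are those of the target skeleton (C1 ketone, C2=C3 with the methyl on C3, cyclobutane C4–C5–C11–C10, C6 gem-dimethyl, C7 isovalerate, C8 methylene, C9 senecioate) and are used for every intermediate.
- Methyl nerate is taken to be purchasable as the 2Z isomer free of the 2E isomer.
- The (R)-phosphoric acid of step 2 is taken to give the R carbinol, as it does with aromatic and α,β-unsaturated aldehydes; if the sense were opposite, the (S)-acid would be used.
- The D-fructose-derived ketone of step 5 is taken to give R at the CH carbon of the epoxide of a 2-methylalk-2-ene.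

## Structural features

The target is a longipinane. A cyclobutane (C4–C5–C11–C10) is shared by a cyclohexenone (C1 ketone, C2=C3, bridgeheads C4 and C11) and by a seven-membered ring (C5–C6–C7–C8–C9–C10) that spans C5 and C10 on the face away from the C1–C3 bridge. Of the six stereocentres, four (C4, C5, C11, C10) are contiguous on the cyclobutane; C10 is quaternary, with its methyl syn to the cyclohexenone bridge, and adjoins the oxygenated C9, while C7 adjoins the gem-dimethyl carbon C6 and is trans to C9 across the seven-membered ring. Two different esters sit on this 1,3-diol (isovalerate on C7, senecioate on C9), so the hydroxyls must be told apart and acyl migration avoided. Fragile elements are the strained pinane-type core (cationic conditions invite Wagner–Meerwein shifts), the conjugated senecioate and the enone. The real difficulty is the cyclobutane, which carries the quaternary C10, joins both other rings and must be made as one enantiomer. The key step reads it as the union of a C5=C4 ketene with the E-configured C10=C11 alkene of a head-to-tail farnesane chain, with C1–C2–C3 as the tether that becomes the cyclohexene. The C5 carbonyl left by that union is then the point where C6 is attached to close the seven-membered ring.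

## Logic of the disconnections

The C9–O acyl bond of 20 is cut first, giving 19. The senecioate is the most sensitive group, so it goes on last, after every oxidation, radical and fluoride step. The forward step must acylate a hindered hydroxyl next to quaternary C10 without deconjugating the acyl group.

The C9 hydroxyl of 19 is masked as the silyl ether in 18 (O–Si bond). One silyl group on C9 keeps C9–O and C7–O distinguishable from the open chain to the end. Its removal must not create an alkoxide that could pull the C7 ester across.

The C1 carbonyl oxygen of 18 is removed, giving 17. C1 is the allylic methylene that the cycloaddition tether leaves behind, so no enone has to pass through the radical steps. The forward oxidation must take the ring methylene and not the C3 methyl or the bridgehead C4–H.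

The C5–H bond of 17 is traced back to the C5–O bond of 16 and 15. This adds an oxygen, but it lets C5 be a carbonyl carbon in the ring-closing step. The forward step is the deoxygenation of a hindered tertiary cyclobutanol through a C5 radical; configuration is no issue because the ring holds C6 anti to the C1–C3 bridge.

The C7–O acyl bond of 15 is cut to give 14. There C7 carries the only free secondary hydroxyl (C9 silylated, C5 tertiary), so the isovalerate needs no further protecting group.

The C5–C6 bond of 14 is cut, which opens the seven-membered ring and returns the C5 ketone and a C6–C7 epoxide in 13. A quaternary C6 next to an oxygenated C7 is what a tertiary radical from an epoxide provides, and the tricycle becomes a bicycle with a side chain. The forward step needs the C6 radical to add to the C5 carbonyl faster than it is reduced.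

The bonds C4–C10 and C5–C11 of 13 are cut together, leading through 12 to 11. Two rings and the stereocentres C4, C10 and C11 disappear, and an open chain holding all fifteen skeletal carbons in farnesane order remains. The forward step has three demands.
- HCl must be lost through C2 and not through the C3 methyl. This is why 11 is the 2Z isomer: in a 2E chloride the methyl is the group cis to the acyl chloride, and the exocyclic-methylene isomer of 13 would be expected.
- The E geometry of C10=C11 must be transferred to C10.
- One face of C10=C11 must be preferred. Only the C9 stereocentre can help, and since C11 bears a hydrogen cis to C9, allylic 1,3-strain is weak; the bias rests on the rotamer about C9–C10 that the C10 methyl imposes.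

The C5–Cl bond of 11 goes back to 10 and this to 9. The demand is neutrality: no HCl may meet the epoxide or isomerise the 2Z double bond.

The epoxide oxygen on C6–C7 of 9 is removed to give 8. The epoxide is installed before the rings so that no oxidant is used in the presence of the strained β,γ-unsaturated cyclobutanone of 13 (Baeyer–Villiger risk) or its ring alkene; it is a spectator in the cycloaddition. The forward step must select C6=C7 among three trisubstituted alkenes and set C7 by reagent control.

The O–Si bond of 8 is cut to give 7; the silyl ether also shields C10=C11 during the epoxidation.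

The C6=C7 double bond of 7 is cut by a metathesis transform into 5 and 6, which reduces the prenyl group to a vinyl group.

The C8–C9 bond of 5 is cut into 3 and 4. This is where absolute configuration enters, by catalyst control at C9.

The C9 oxygen of 3 is removed, through 2, to the E-methyl group of 1.

## Other disconnections considered

Alternative 1: The cut is C10–C11. In the forward sense the 6–7 fused bicyclic diketone A2 is deprotonated twice with LiN(iPr)2 (cross-conjugated C11 enolate, C10 α′-enolate) and oxidised with Fe(acac)3 (trivalent iron) to the tricycle A1.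
- In favour: both carbonyls and the C7 oxygen are in place, so neither a late C1 oxidation nor a C5 deoxygenation is needed. On oxidation-state economy this is better than the chosen plan.
- Against: the step must close a four-membered ring by joining two enolate carbons, one of them fully substituted, against about 26 kcal/mol of strain. Oxidative enolate coupling is established for less strained rings and for intermolecular cases. The resulting 1,4-diketone inside a cyclobutane is prone to reopening. A1 still needs the 7,9-trans diol to be set from a vinylogous ester beside the C1 enone and the two esters to be differentiated.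
- Comparison: structurally both plans target the cyclobutane, but the chosen one makes two of its bonds concertedly from an open chain, whereas here the most hindered bond is made last. Mechanistically the chosen step has the closer analogy. The steps after A1 should be fewer than after 13, but A2 needs a longer preparation than 11, so overall length is expected to be comparable at best.

Alternative 2: The cuts are C4–C5 and C1–C11, followed later by a shift of C10 from C1 to C11. On heating, the silyloxycyclopentadiene A4 with its tethered E-vinylboronate should give the norbornene A3; oxidation of the C–B bond, activation and a semipinacol-type 1,2-shift would then convert the norbornyl into the pinyl skeleton and create the C1 ketone.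
- In favour: two rings and four stereocentres form at once, which is more than the chosen step builds. C1, C7 and C9 are oxygenated from the start, so no late C–H oxidation or deoxygenation is needed. The quaternary C10 blocks hydrogen shifts in the diene, and the endo boronate is placed anti to the C1–C10 bond.
- Against: the tether ring is seven-membered and the partners are electronically mismatched (electron-rich diene, weakly activated boronate). The quaternary C10 stereocentre of A4 must be set beforehand relative to C9 and C7. The shift runs toward the more strained skeleton, and four protecting or masking groups are carried.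
- Comparison: both key steps are pericyclic. The alternative is superior in stereocentres set and in oxidation pattern, the chosen plan in the length of the way to its precursor (seven steps) and in the directness of the analogy; the number of steps after the key step is probably similar.

Alternative 3: The cut is C5–C11. Visible-light excitation of the ene-1,11-dione A6 would move a C5 hydrogen to the C11 carbonyl oxygen, and the 1,4-biradical would close to the α-ketol A5.
- In favour: the last ring is formed on a molecule that already carries both esters, C5 needs no prior functionalisation, and only the removal of the C11 hydroxyl separates A5 from the target. After the key step this is clearly better than the chosen plan in step economy.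
- Against: several other hydrogens are within reach of the excited dione (C8–H2; from the C1 side the acyloxy-activated C9–H and the C10 methyl), and the biradical can fragment instead of closing to a strained ring. The C11 hydroxyl is tertiary, at a bridgehead, where an enolate-based α-deoxygenation is not available, so its removal is about as hard as the C5 deoxygenation of the chosen plan (equal on this point). A6, with its quaternary C10 and trans-diester, is itself a long synthesis.
- Comparison: structurally only one cyclobutane bond is made. Mechanistically a photochemical biradical closure replaces a thermal cycloaddition with a closer analogy. The steps saved at the end are expected to be spent before the key step.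

Key step: step 8

## Route

Step 1
Reactants: 1 methyl nerate, methyl (2Z)-3,7-dimethylocta-2,6-dienoate
Product: 3 methyl (2Z,6E)-3,7-dimethyl-8-oxoocta-2,6-dienoate, via the 8-hydroxy ester 2 (not isolated)
Conditions: SeO2 (1.3 equiv), 1,4-dioxane, 90 °C
Reagents that add atoms: selenium dioxide O=[Se]=O
Why: Riley allylic oxidation (ene reaction, then [2,3]-shift) attacks the electron-rich distal alkene C10=C11 at its E-methyl group (C9) and carries on to the enal; the conjugated C3=C4 alkene is inert and the 2Z geometry is untouched.

Step 2
Reactants: 3 methyl (2Z,6E)-3,7-dimethyl-8-oxoocta-2,6-dienoate; 4 allylboronic acid pinacol ester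
Product: 5 methyl (2Z,6E,8R)-8-hydroxy-3,7-dimethylundeca-2,6,10-trienoate
Conditions: (R)-3,3′-bis(2,4,6-triisopropylphenyl)-1,1′-binaphthyl-2,2′-diyl hydrogen phosphate (5 mol%), toluene, −30 °C
Reagents that add atoms: none
Why: Chiral phosphoric acid-catalysed allylboration adds the allyl group 1,2 to the enal through a chair six-membered transition state; the new C9 stereocentre is set by the catalyst, whose (R) enantiomer is expected to give the R carbinol.

Step 3
Reactants: 5 methyl (2Z,6E,8R)-8-hydroxy-3,7-dimethylundeca-2,6,10-trienoate; 6 2-methylbut-2-ene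
Product: 7 methyl (2Z,6E,8R)-8-hydroxy-3,7,11-trimethyldodeca-2,6,10-trienoate
Conditions: second-generation Grubbs catalyst (H2IMes)(PCy3)Cl2Ru=CHPh (5 mol%), 6 as co-solvent, CH2Cl2, 40 °C
Reagents that add atoms: none
Why: Olefin cross-metathesis: only the terminal vinyl group initiates readily, the trisubstituted and conjugated alkenes are inert, and the excess of 6 caps the chain as the prenyl alkene C6=C7 with loss of propene.

Step 4
Reactants: 7 methyl (2Z,6E,8R)-8-hydroxy-3,7,11-trimethyldodeca-2,6,10-trienoate
Product: 8 methyl (2Z,6E,8R)-8-[(tert-butyldimethylsilyl)oxy]-3,7,11-trimethyldodeca-2,6,10-trienoate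
Conditions: TBSCl, imidazole, DMF, rt
Reagents that add atoms: tert-butyldimethylsilyl chloride CC(C)(C)[Si](C)(C)Cl
Why: Standard silylation of a secondary allylic alcohol; the bulky ether shields C10=C11 in step 5 and tolerates the base, titanium, radical and chromium steps that follow.

Step 5
Reactants: 8 methyl (2Z,6E,8R)-8-[(tert-butyldimethylsilyl)oxy]-3,7,11-trimethyldodeca-2,6,10-trienoate
Product: 9 methyl (2Z,6E,8R)-8-[(tert-butyldimethylsilyl)oxy]-9-[(2R)-3,3-dimethyloxiran-2-yl]-3,7-dimethylnona-2,6-dienoate
Conditions: D-fructose-derived Shi ketone (0.3 equiv), KHSO5 (as 2KHSO5·KHSO4·K2SO4), K2CO3, Bu4NHSO4 (cat.), MeCN/CH2(OMe)2, aq. Na2B4O7 buffer (pH 10.5), 0 °C, stopped short of full conversion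
Reagents that add atoms: potassium peroxymonosulfate [K+].[O-]S(=O)(=O)OO
Why: Shi asymmetric epoxidation: the chiral dioxirane takes the most electron-rich and least hindered alkene, C6=C7, since C10=C11 is shielded by the allylic silyloxy group and C3=C4 is conjugated to the ester; C7 is set R by reagent control, and partial conversion limits bis-epoxide.

Step 6
Reactants: 9 methyl (2Z,6E,8R)-8-[(tert-butyldimethylsilyl)oxy]-9-[(2R)-3,3-dimethyloxiran-2-yl]-3,7-dimethylnona-2,6-dienoate
Product: 10 (2Z,6E,8R)-8-[(tert-butyldimethylsilyl)oxy]-9-[(2R)-3,3-dimethyloxiran-2-yl]-3,7-dimethylnona-2,6-dienoic acid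
Conditions: LiOH·H2O, THF/MeOH/H2O, 40 °C; then cold dilute H3PO4 to pH 4–5
Reagents that add atoms: lithium hydroxide [Li+].[OH-]
Why: Saponification; the trisubstituted epoxide, the silyl ether and the Z-enoate are stable to hydroxide, and the acid is released at pH 4–5 in the cold so that the epoxide is not opened.

Step 7
Reactants: 10 (2Z,6E,8R)-8-[(tert-butyldimethylsilyl)oxy]-9-[(2R)-3,3-dimethyloxiran-2-yl]-3,7-dimethylnona-2,6-dienoic acid
Product: 11 (2Z,6E,8R)-8-[(tert-butyldimethylsilyl)oxy]-9-[(2R)-3,3-dimethyloxiran-2-yl]-3,7-dimethylnona-2,6-dienoyl chloride (acyl carbon C5, silyloxy carbon C9, oxirane CH C7)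
Conditions: 1-chloro-N,N,2-trimethylprop-1-en-1-amine (1.2 equiv), CH2Cl2, 0 °C to rt; concentrated and used crude
Reagents that add atoms: 1-chloro-N,N,2-trimethylprop-1-en-1-amine CC(C)=C(Cl)N(C)C
Why: Ghosez's chloroenamine makes the acyl chloride under neutral conditions (the by-product is an amide, no HCl is formed), which spares the epoxide and silyl ether and avoids acid-catalysed Z/E isomerisation of the enoyl chloride.

Step 8
Reactants: 11 (2Z,6E,8R)-8-[(tert-butyldimethylsilyl)oxy]-9-[(2R)-3,3-dimethyloxiran-2-yl]-3,7-dimethylnona-2,6-dienoyl chloride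
Product: 13 (1R,5S,7S)-7-{(1R)-1-[(tert-butyldimethylsilyl)oxy]-2-[(2R)-3,3-dimethyloxiran-2-yl]ethyl}-2,7-dimethylbicyclo[3.1.1]hept-2-en-6-one, via vinylketene 12 (not isolated)
Conditions: Et3N (5 equiv), toluene, 110 °C, slow addition of 11 (final 0.005 M)
Reagents that add atoms: none
Why: Et3N removes HCl by 1,4-elimination from the γ-carbon cis to the acyl group, which in the 2Z chloride is the C2 methylene and not the C3 methyl, so vinylketene 12 (O=C5=C4–C3(Me)=C2) should form with C1 cis to C4. Its electrophilic C5 bonds to the less substituted C11 while the charge developing at tertiary C10 is taken up by C4, a concerted asynchronous thermal [2+2]; the closest known reaction type is the intramolecular cycloaddition of vinylketenes from 3-methylalka-2,6-dienoyl chlorides, which leads to bicyclo[3.1.1]heptan-6-ones of the pinane family. The cyclobutanone (C4, C5, C11, C10) closes by this 2+2 union, and the cyclohexene (C11, C1, C2, C3, C4, C5) closes as the ring of the three-atom tether, which is too short for the fused mode and so enforces the crossed, bridged mode. C4 and C11 are bridgeheads whose relation is fixed by the bicycle, and C10 is fixed relative to them by suprafacial addition to the E alkene, which puts the C10 methyl over the cyclohexene and the C9 chain on the side of C5. The absolute sense depends on which face of C10=C11 is attacked, and only the adjacent C9 stereocentre can tell the faces apart: with C9–H turned toward the C10 methyl and the silyloxy group anti to the incoming C4, the C8 methylene lies under the forming ring and 13 results. This preference is expected to be moderate at best because the inside-alkoxy rotamer opens the other face; the two products are diastereomers and separable, so a poor ratio costs material but not optical purity. Chemoselectivity rests on distance (the epoxide end of the chain cannot reach the ketene) and on high dilution, which suppresses ketene dimerisation.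

Step 9
Reactants: 13 (1R,5S,7S)-7-{(1R)-1-[(tert-butyldimethylsilyl)oxy]-2-[(2R)-3,3-dimethyloxiran-2-yl]ethyl}-2,7-dimethylbicyclo[3.1.1]hept-2-en-6-one
Product: 14 (7R,9R)-9-[(tert-butyldimethylsilyl)oxy]longipin-2-ene-5,7-diol (C5–OH syn to the C1–C3 bridge; C4, C10, C11 as in 20)
Conditions: Cp2TiCl2 (2.5 equiv), Zn dust, THF, rt, the resulting Cp2TiCl solution added slowly to 13; then aq. NaH2PO4
Reagents that add atoms: none
Why: Cp2TiCl (trivalent titanium) opens the epoxide homolytically to the tertiary C6 radical with the titanium alkoxide on C7, and this radical adds 7-exo to the C5 carbonyl, which a second Cp2TiCl reduces at once to the alkoxide so that the addition is not reversed (radical epoxide opening with carbonyl addition). The chain hangs from C10 on the C5 side, C7 is untouched, and the C5 configuration is forced because C6 can only enter anti to the C1–C3 bridge.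

Step 10
Reactants: 14 (7R,9R)-9-[(tert-butyldimethylsilyl)oxy]longipin-2-ene-5,7-diol
Product: 15 (7R,9R)-9-[(tert-butyldimethylsilyl)oxy]-5-hydroxylongipin-2-en-7-yl 3-methylbutanoate
Conditions: 3-methylbutanoyl chloride, pyridine, DMAP (cat.), CH2Cl2, 0 °C to rt
Reagents that add atoms: 3-methylbutanoyl chloride CC(C)CC(=O)Cl
Why: DMAP-catalysed acylation of the only free secondary hydroxyl (C7); the tertiary cyclobutanol at C5 is far more hindered and should stay free.

Step 11
Reactants: 15 (7R,9R)-9-[(tert-butyldimethylsilyl)oxy]-5-hydroxylongipin-2-en-7-yl 3-methylbutanoate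
Product: 16 (7R,9R)-9-[(tert-butyldimethylsilyl)oxy]-5-[(methoxyoxalyl)oxy]longipin-2-en-7-yl 3-methylbutanoate
Conditions: methyl chlorooxoacetate, pyridine, DMAP, CH2Cl2, rt
Reagents that add atoms: methyl chlorooxoacetate COC(=O)C(=O)Cl
Why: Methyl oxalyl chloride is reactive enough to acylate hindered tertiary alcohols without forming an alkoxide, which avoids migration of the C7 ester and alkoxide-induced opening of the vinyl-substituted cyclobutanol.

Step 12
Reactants: 16 (7R,9R)-9-[(tert-butyldimethylsilyl)oxy]-5-[(methoxyoxalyl)oxy]longipin-2-en-7-yl 3-methylbutanoate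
Product: 17 (7R,9R)-9-[(tert-butyldimethylsilyl)oxy]longipin-2-en-7-yl 3-methylbutanoate (C5–H syn to the C1–C3 bridge)
Conditions: Bu3SnH (3 equiv), AIBN (cat.), toluene, 110 °C
Reagents that add atoms: none
Why: Radical deoxygenation of a tertiary methyl oxalate (Barton–McCombie type): stannyl radical addition and fragmentation give the tertiary C5 radical, which takes hydrogen from Bu3SnH. The ring holds C6 anti to the C1–C3 bridge, so hydrogen can only arrive on the syn face; opening of the cyclobutyl radical is stereoelectronically slow and is outrun by a high stannane concentration.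

Step 13
Reactants: 17 (7R,9R)-9-[(tert-butyldimethylsilyl)oxy]longipin-2-en-7-yl 3-methylbutanoate
Product: 18 (7R,9R)-9-[(tert-butyldimethylsilyl)oxy]-1-oxolongipin-2-en-7-yl 3-methylbutanoate
Conditions: CrO3, 3,5-dimethylpyrazole, CH2Cl2, −20 °C
Reagents that add atoms: chromium trioxide O=[Cr](=O)=O
Why: Allylic oxidation by the CrO3·3,5-dimethylpyrazole complex (hexavalent chromium) turns the ring methylene next to the trisubstituted alkene into the enone, as in the conversion of α-pinene into verbenone; the other allylic positions are a bridgehead C–H and a methyl group, and the ester and silyl ether are inert.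

Step 14
Reactants: 18 (7R,9R)-9-[(tert-butyldimethylsilyl)oxy]-1-oxolongipin-2-en-7-yl 3-methylbutanoate
Product: 19 (7R,9R)-9-hydroxy-1-oxolongipin-2-en-7-yl 3-methylbutanoate
Conditions: HF·pyridine, pyridine, THF, 0 °C to rt
Reagents that add atoms: none
Why: Fluoride cleavage of the silyl ether under buffered acidic conditions; no alkoxide is formed, so the C7 ester should not migrate to C9 and the enone is untouched.

Step 15
Reactants: 19 (7R,9R)-9-hydroxy-1-oxolongipin-2-en-7-yl 3-methylbutanoate
Product: 20 CNP0335239.1, (7R,9R)-7-[(3-methylbutanoyl)oxy]-1-oxolongipin-2-en-9-yl 3-methylbut-2-enoate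
Conditions: 3-methylbut-2-enoyl chloride, pyridine, DMAP (cat.), CH2Cl2, 0 °C to rt
Reagents that add atoms: 3-methylbut-2-enoyl chloride CC(C)=CC(=O)Cl
Why: DMAP-catalysed acylation of the hindered secondary C9 hydroxyl; the weak base pyridine and low temperature are chosen so that the acyl chloride is not deprotonated to a vinylketene, which would give the deconjugated ester.

## Compound list

1 | methyl nerate, methyl (2Z)-3,7-dimethylocta-2,6-dienoate | COC(=O)/C=C(/C)CCC=C(C)C | starting material
2 | methyl (2Z,6E)-8-hydroxy-3,7-dimethylocta-2,6-dienoate | COC(=O)/C=C(/C)CC/C=C(\C)CO | intermediate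
3 | methyl (2Z,6E)-3,7-dimethyl-8-oxoocta-2,6-dienoate | COC(=O)/C=C(/C)CC/C=C(\C)C=O | intermediate
4 | allylboronic acid pinacol ester | C=CCB1OC(C)(C)C(C)(C)O1 | starting material
5 | methyl (2Z,6E,8R)-8-hydroxy-3,7-dimethylundeca-2,6,10-trienoate | COC(=O)/C=C(/C)CC/C=C(\C)[C@H](O)CC=C | intermediate
6 | 2-methylbut-2-ene | CC=C(C)C | starting material
7 | methyl (2Z,6E,8R)-8-hydroxy-3,7,11-trimethyldodeca-2,6,10-trienoate | COC(=O)/C=C(/C)CC/C=C(\C)[C@H](O)CC=C(C)C | intermediate
8 | methyl (2Z,6E,8R)-8-[(tert-butyldimethylsilyl)oxy]-3,7,11-trimethyldodeca-2,6,10-trienoate | COC(=O)/C=C(/C)CC/C=C(\C)[C@H](O[Si](C)(C)C(C)(C)C)CC=C(C)C | intermediate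
9 | methyl (2Z,6E,8R)-8-[(tert-butyldimethylsilyl)oxy]-9-[(2R)-3,3-dimethyloxiran-2-yl]-3,7-dimethylnona-2,6-dienoate | COC(=O)/C=C(/C)CC/C=C(\C)[C@H](O[Si](C)(C)C(C)(C)C)C[C@H]1OC1(C)C | intermediate
10 | (2Z,6E,8R)-8-[(tert-butyldimethylsilyl)oxy]-9-[(2R)-3,3-dimethyloxiran-2-yl]-3,7-dimethylnona-2,6-dienoic acid | OC(=O)/C=C(/C)CC/C=C(\C)[C@H](O[Si](C)(C)C(C)(C)C)C[C@H]1OC1(C)C | intermediate
11 | (2Z,6E,8R)-8-[(tert-butyldimethylsilyl)oxy]-9-[(2R)-3,3-dimethyloxiran-2-yl]-3,7-dimethylnona-2,6-dienoyl chloride (precursor of the key step) | ClC(=O)/C=C(/C)CC/C=C(\C)[C@H](O[Si](C)(C)C(C)(C)C)C[C@H]1OC1(C)C | intermediate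
12 | (3Z,6E,8R)-8-[(tert-butyldimethylsilyl)oxy]-9-[(2R)-3,3-dimethyloxiran-2-yl]-3,7-dimethylnona-1,3,6-trien-1-one (vinylketene) | O=C=C/C(C)=C\C/C=C(\C)[C@H](O[Si](C)(C)C(C)(C)C)C[C@H]1OC1(C)C | intermediate
13 | (1R,5S,7S)-7-{(1R)-1-[(tert-butyldimethylsilyl)oxy]-2-[(2R)-3,3-dimethyloxiran-2-yl]ethyl}-2,7-dimethylbicyclo[3.1.1]hept-2-en-6-one (product of the key step; C10 methyl over the cyclohexene) | CC1(C)O[C@@H]1C[C@@H](O[Si](C)(C)C(C)(C)C)[C@@]2(C)[C@@H]3CC=C(C)[C@H]2C3=O | intermediate
14 | (7R,9R)-9-[(tert-butyldimethylsilyl)oxy]longipin-2-ene-5,7-diol (C5–OH syn to the C1–C3 bridge) | CC(C)(C)[Si](C)(C)O[C@@H]1C[C@@H](O)C(C)(C)[C@]2(O)[C@H]3CC=C(C)[C@@H]2[C@]31C | intermediate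
15 | (7R,9R)-9-[(tert-butyldimethylsilyl)oxy]-5-hydroxylongipin-2-en-7-yl 3-methylbutanoate | CC(C)(C)[Si](C)(C)O[C@@H]1C[C@@H](OC(=O)CC(C)C)C(C)(C)[C@]2(O)[C@H]3CC=C(C)[C@@H]2[C@]31C | intermediate
16 | (7R,9R)-9-[(tert-butyldimethylsilyl)oxy]-5-[(methoxyoxalyl)oxy]longipin-2-en-7-yl 3-methylbutanoate | CC(C)(C)[Si](C)(C)O[C@@H]1C[C@@H](OC(=O)CC(C)C)C(C)(C)[C@]2(OC(=O)C(=O)OC)[C@H]3CC=C(C)[C@@H]2[C@]31C | intermediate
17 | (7R,9R)-9-[(tert-butyldimethylsilyl)oxy]longipin-2-en-7-yl 3-methylbutanoate | CC(C)(C)[Si](C)(C)O[C@@H]1C[C@@H](OC(=O)CC(C)C)C(C)(C)[C@@H]2[C@H]3CC=C(C)[C@@H]2[C@]31C | intermediate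
18 | (7R,9R)-9-[(tert-butyldimethylsilyl)oxy]-1-oxolongipin-2-en-7-yl 3-methylbutanoate | CC(C)(C)[Si](C)(C)O[C@@H]1C[C@@H](OC(=O)CC(C)C)C(C)(C)[C@@H]2[C@H]3C(=O)C=C(C)[C@@H]2[C@]31C | intermediate
19 | (7R,9R)-9-hydroxy-1-oxolongipin-2-en-7-yl 3-methylbutanoate | O[C@@H]1C[C@@H](OC(=O)CC(C)C)C(C)(C)[C@@H]2[C@H]3C(=O)C=C(C)[C@@H]2[C@]31C | intermediate
20 | CNP0335239.1, (4R,5S,7R,9R,10R,11R)-7-[(3-methylbutanoyl)oxy]-1-oxolongipin-2-en-9-yl 3-methylbut-2-enoate | CC(C)=CC(=O)O[C@@H]1C[C@@H](OC(=O)CC(C)C)C(C)(C)[C@@H]2[C@H]3C(=O)C=C(C)[C@@H]2[C@]31C | target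

## Step count and least certain steps

Total step count: 15. Longest linear sequence: 15 steps (1 to 20).

**Step 8 (key step).** Most likely to go wrong: poor facial selectivity at C10=C11. The C9 substituents lie beside a forming four-membered ring that is almost symmetrical about the C10···C5 axis, and the inside-alkoxy rotamer may even make the wrong face the preferred one. Some loss of HCl through the C3 methyl after Z/E scrambling would be a second leak.

Fallback (sets out from 3, returns at 15): the relay is reversed, so that the preferred face becomes the right one, and C9 is corrected once the cyclobutanone is consumed.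
- Aldehyde 3 is allylated with the (S)-phosphoric acid to the 8S alcohol F1.
- The operations of steps 3 to 7 follow: cross-metathesis to the prenyl alcohol F2, silylation to the silyl ether F3, Shi epoxidation with the same ketone to the epoxide F4, saponification to the acid F5, and the chloroenamine to the acyl chloride F6.
- Et3N in hot toluene gives the vinylketene F7, which should now close mainly to the 9-epi bicyclic ketone F8 with C4, C10 and C11 as in 13.
- Cp2TiCl closes the 9-epi diol F9, isovalerylation gives the ester F10, and HF·pyridine the 9-epi alcohol F11.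
- Dess–Martin periodinane gives the C9 ketone F12. Catecholborane with (S)-2-methyl-CBS-oxazaborolidine (large group: the quaternary C10 side) is expected to give the 9R alcohol F13 by reagent control.
- TBSCl and imidazole silylate the secondary hydroxyl of F13 and return 15.

**Step 7.** Most likely to go wrong: opening of the epoxide by chloride (chlorohydrin formation) while the acyl chloride is made, or later at 110 °C beside Et3NH+Cl−.

Fallback (sets out from 8, returns at 13): the C6=C7 alkene is carried through the ring construction and is oxidised only after the cyclobutanone has been masked by reduction.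
- 8 is saponified to the trienoic acid F14 and converted with the chloroenamine into the acyl chloride F15.
- Et3N in hot toluene gives the vinylketene F16, which closes to the prenyl bicyclic ketone F17.
- NaBH4 gives the cyclobutanol F18 (either C5 epimer serves), Shi epoxidation the epoxy alcohol F19, and Dess–Martin periodinane returns 13.

**Step 9.** Most likely to go wrong: premature quenching of the C6 radical, by reduction with a second Cp2TiCl and β-hydride loss, before the seven-membered closure.

Fallback (sets out from 13, returns at 15): the same radical is generated by hydrogen-atom transfer to an alkene instead.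
- Excess Cp2TiCl added in one portion turns 13 deliberately into the allylic alcohol F20, and isovalerylation gives the allylic ester F21.
- Fe(acac)3 (trivalent iron) and PhSiH3 in EtOH at 60 °C transfer a hydrogen atom to the terminal CH2 of the isopropenyl group. The C6 radical adds to the C5 ketone and the alkoxy radical is reduced by divalent iron, which gives 15 directly.

**Step 11.** Most likely to go wrong: failure to acylate the tertiary cyclobutanol flanked by the quaternary C6, or forcing conditions that move the C7 ester.

Fallback (sets out from 15, returns at 17): the C5–O bond is broken without derivatisation, by titanium-catalysed homolysis of the free tertiary alcohol (Cp*TiCl3 catalytic, Zn, Et3SiCl, PhSiH3). Trivalent titanium removes the hydroxyl and the silane supplies the hydrogen atom. No new compound is made, and steps 11 and 12 are replaced together.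

## Further compounds

F1 | step 8 | methyl (2Z,6E,8S)-8-hydroxy-3,7-dimethylundeca-2,6,10-trienoate | COC(=O)/C=C(/C)CC/C=C(\C)[C@@H](O)CC=C
F2 | step 8 | methyl (2Z,6E,8S)-8-hydroxy-3,7,11-trimethyldodeca-2,6,10-trienoate | COC(=O)/C=C(/C)CC/C=C(\C)[C@@H](O)CC=C(C)C
F3 | step 8 | methyl (2Z,6E,8S)-8-[(tert-butyldimethylsilyl)oxy]-3,7,11-trimethyldodeca-2,6,10-trienoate | COC(=O)/C=C(/C)CC/C=C(\C)[C@@H](O[Si](C)(C)C(C)(C)C)CC=C(C)C
F4 | step 8 | methyl (2Z,6E,8S)-8-[(tert-butyldimethylsilyl)oxy]-9-[(2R)-3,3-dimethyloxiran-2-yl]-3,7-dimethylnona-2,6-dienoate | COC(=O)/C=C(/C)CC/C=C(\C)[C@@H](O[Si](C)(C)C(C)(C)C)C[C@H]1OC1(C)C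
F5 | step 8 | (2Z,6E,8S)-8-[(tert-butyldimethylsilyl)oxy]-9-[(2R)-3,3-dimethyloxiran-2-yl]-3,7-dimethylnona-2,6-dienoic acid | OC(=O)/C=C(/C)CC/C=C(\C)[C@@H](O[Si](C)(C)C(C)(C)C)C[C@H]1OC1(C)C
F6 | step 8 | (2Z,6E,8S)-8-[(tert-butyldimethylsilyl)oxy]-9-[(2R)-3,3-dimethyloxiran-2-yl]-3,7-dimethylnona-2,6-dienoyl chloride | ClC(=O)/C=C(/C)CC/C=C(\C)[C@@H](O[Si](C)(C)C(C)(C)C)C[C@H]1OC1(C)C
F7 | step 8 | (3Z,6E,8S)-8-[(tert-butyldimethylsilyl)oxy]-9-[(2R)-3,3-dimethyloxiran-2-yl]-3,7-dimethylnona-1,3,6-trien-1-one | O=C=C/C(C)=C\C/C=C(\C)[C@@H](O[Si](C)(C)C(C)(C)C)C[C@H]1OC1(C)C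
F8 | step 8 | 9-epi bicyclic ketone, C9 epimer of 13 | CC1(C)O[C@@H]1C[C@H](O[Si](C)(C)C(C)(C)C)[C@@]2(C)[C@@H]3CC=C(C)[C@H]2C3=O
F9 | step 8 | 9-epi diol, C9 epimer of 14 | CC(C)(C)[Si](C)(C)O[C@H]1C[C@@H](O)C(C)(C)[C@]2(O)[C@H]3CC=C(C)[C@@H]2[C@]31C
F10 | step 8 | 9-epi ester, C9 epimer of 15 | CC(C)(C)[Si](C)(C)O[C@H]1C[C@@H](OC(=O)CC(C)C)C(C)(C)[C@]2(O)[C@H]3CC=C(C)[C@@H]2[C@]31C
F11 | step 8 | (7R,9S)-5,9-dihydroxylongipin-2-en-7-yl 3-methylbutanoate | O[C@H]1C[C@@H](OC(=O)CC(C)C)C(C)(C)[C@]2(O)[C@H]3CC=C(C)[C@@H]2[C@]31C
F12 | step 8 | (7R)-5-hydroxy-9-oxolongipin-2-en-7-yl 3-methylbutanoate | O=C1C[C@@H](OC(=O)CC(C)C)C(C)(C)[C@]2(O)[C@H]3CC=C(C)[C@@H]2[C@]31C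
F13 | step 8 | (7R,9R)-5,9-dihydroxylongipin-2-en-7-yl 3-methylbutanoate | O[C@@H]1C[C@@H](OC(=O)CC(C)C)C(C)(C)[C@]2(O)[C@H]3CC=C(C)[C@@H]2[C@]31C
F14 | step 7 | (2Z,6E,8R)-8-[(tert-butyldimethylsilyl)oxy]-3,7,11-trimethyldodeca-2,6,10-trienoic acid | OC(=O)/C=C(/C)CC/C=C(\C)[C@H](O[Si](C)(C)C(C)(C)C)CC=C(C)C
F15 | step 7 | (2Z,6E,8R)-8-[(tert-butyldimethylsilyl)oxy]-3,7,11-trimethyldodeca-2,6,10-trienoyl chloride | ClC(=O)/C=C(/C)CC/C=C(\C)[C@H](O[Si](C)(C)C(C)(C)C)CC=C(C)C
F16 | step 7 | (3Z,6E,8R)-8-[(tert-butyldimethylsilyl)oxy]-3,7,11-trimethyldodeca-1,3,6,10-tetraen-1-one | O=C=C/C(C)=C\C/C=C(\C)[C@H](O[Si](C)(C)C(C)(C)C)CC=C(C)C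
F17 | step 7 | (1R,5S,7S)-7-{(1R)-1-[(tert-butyldimethylsilyl)oxy]-4-methylpent-3-en-1-yl}-2,7-dimethylbicyclo[3.1.1]hept-2-en-6-one | CC(C)=CC[C@@H](O[Si](C)(C)C(C)(C)C)[C@@]1(C)[C@@H]2CC=C(C)[C@H]1C2=O
F18 | step 7 | cyclobutanol from F17 (C5 alcohol, mixture of C5 epimers) | CC(C)=CC[C@@H](O[Si](C)(C)C(C)(C)C)[C@@]1(C)[C@@H]2CC=C(C)[C@H]1C2O
F19 | step 7 | epoxy cyclobutanol (7R epoxide, mixture of C5 epimers) | CC1(C)O[C@@H]1C[C@@H](O[Si](C)(C)C(C)(C)C)[C@@]2(C)[C@@H]3CC=C(C)[C@H]2C3O
F20 | step 9 | allylic alcohol from 13 (C7–OH, isopropenyl at C6) | CC(=C)[C@H](O)C[C@@H](O[Si](C)(C)C(C)(C)C)[C@@]1(C)[C@@H]2CC=C(C)[C@H]1C2=O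
F21 | step 9 | allylic 3-methylbutanoate of F20 | CC(=C)[C@H](OC(=O)CC(C)C)C[C@@H](O[Si](C)(C)C(C)(C)C)[C@@]1(C)[C@@H]2CC=C(C)[C@H]1C2=O
F0 | step 11 | none | none
A1 | alternative 1 | 7-methoxylongipina-2,7-diene-1,9-dione | COC1=CC(=O)[C@]2(C)[C@H]3C(C)=CC(=O)[C@@H]2[C@H]3C1(C)C
A2 | alternative 1 | 6–7 fused bicyclic diketone lacking the C10–C11 bond (either C10 epimer) | COC1=CC(=O)C(C)[C@H]2C(C)=CC(=O)C[C@H]2C1(C)C
A3 | alternative 2 | tricyclic norbornene adduct (C1 silyl ether, endo C11 boronate, C9 4-methoxybenzyl ether) | COc1ccc(CO[C@@H]2C[C@@H](O[Si](C)(C)C(C)(C)C)C(C)(C)[C@@H]3[C@@H](B4OC(C)(C)C(C)(C)O4)[C@@]5(O[Si](C)(C)C(C)(C)C)C=C(C)[C@@H]3[C@]52C)cc1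
A4 | alternative 2 | 5,5-disubstituted 1-silyloxycyclopentadiene with tethered E-vinylboronate | COc1ccc(CO[C@H](C[C@@H](O[Si](C)(C)C(C)(C)C)C(C)(C)/C=C/B2OC(C)(C)C(C)(C)O2)[C@]3(C)C=C(C)C=C3O[Si](C)(C)C(C)(C)C)cc1
A5 | alternative 3 | 11-hydroxy derivative of 20 (α-ketol) | CC(C)=CC(=O)O[C@@H]1C[C@@H](OC(=O)CC(C)C)C(C)(C)[C@@H]2[C@@]3(O)C(=O)C=C(C)[C@@H]2[C@]31C
A6 | alternative 3 | 6–7 fused ene-1,11-dione diester lacking the C5–C11 bond | CC(C)=CC(=O)O[C@@H]1C[C@@H](OC(=O)CC(C)C)C(C)(C)C[C@@H]2C(C)=CC(=O)C(=O)[C@@]21C
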